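## Analysis of the target

The chain is numbered C1–C23 from the ethyl end nearest the acetate, so that ring A is the 4H-pyran-4-one O/C3–C7, ring B is the 4H-pyran-4-one O/C15–C19, and C4, C6, C8, C10, C12, C14, C16, C18 and C20 each carry a methyl group. The seven stereocentres fall into three groups that cannot influence each other. These are the tetrad C8–C11 (all R; 8,9-anti, 9,10-syn, 10,11-anti, so O9/O11 are 1,3-anti), the lone C14 (S) beyond the (E)-C12=C13 alkene, and the anti pair C20/C21 (S,S) beyond flat ring B. The three secondary oxygens all differ: O9 is an acetate, O11 an allylic propanoate, O21 a free alcohol. The plan rests on one feature: rings A and B are the same heterocycle, and C8, C14 and C20 are simply the α-carbons of ethyl groups on its C7, C15 and C19, so the target is two copies of 2,6-diethyl-3,5-dimethyl-4H-pyran-4-one (4) tied together by C9–C13. Each of these three centres is a vinylogous α-carbonyl position, and C14, between C15 of ring B and alkene carbon C13, is also allylic; it is therefore the centre most easily epimerised or lost by alkene migration into conjugation, and for the same reason a radical at C14 is well stabilised. Other sensitive points are the ionisable allylic ester at C11, 1,3-acyl migration between O9 and O11, β-elimination whenever C7, C9 or C19 is a ketone, and the Lewis-basic ring carbonyls. The rings are easy; the difficulty is setting three isolated stereochemical groups, telling three alcohols apart, and making C13–C14 without base.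

## Retrosynthetic reasoning

**29 ⇒ 28.** Only O21 needs a mask, because O9 and O11 receive their final esters directly. The last step is removal of one silyl ether under buffered acidic fluoride, which leaves C14 alone.

**28 ⇒ 26 + 11 (key disconnection, C13–C14).**
- This is the only bond whose cleavage both separates the two copies of 4 and removes the orphan centre C14.
- Cutting here allows C14 to enter as a mixture. Chloride 11 gives the planar, ring-B-stabilised radical 27 from either epimer.
- A chiral nickel catalyst under reducing, base-free conditions joins 27 to the alkenyl iodide 26 and sets C14 by catalyst control.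
- The forward reaction must keep the E geometry, spare the allylic propanoate, and favour cross-coupling over homocoupling.

**26 ⇒ 25 ⇒ 22 + 23 (O–acyl bonds, C9–H).**
- The pattern "O11 propanoate, O9 different, 1,3-anti" is what an Evans–Tishchenko reduction of β-hydroxy ketone 22 with propanal 23 delivers.
- That reduction puts the ester on O11, sets C9 anti to C11, and leaves O9 free for acetylation, so no protecting group is needed.
- In 22, C8 lies between C9=O and ring A and is labile. The reduction is therefore asked to select the Felkin–Anh-matched C8 epimer from an equilibrating pair.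

**22 ⇒ 4 + 19 (C8–C9).** Because C8 need not be controlled at this stage, the bond can be made by simple acyl transfer from the active imide 19 to the lithium dienolate 20 of the symmetrical pyranone 4. Ring A arrives complete in one operation.

**19 ⇒ 18 + 15 (C10–C11); 18 ⇒ 16 + 17; 15 ⇒ 14 ⇒ 12.**
- An auxiliary-controlled anti-aldol sets C10 and C11. Its product is already O-silylated and is an acyl donor.
- The E-iodoalkene of 15 comes from syn-carbometallation of alkyne 12.

**11 ⇒ 9 ⇒ 8 ⇒ 7 ⇒ 4 + 5 (C14–Cl, O–Si, C21–H, C20–C21).**
- The second copy of 4 is acylated with 5 through its sodium dienolate 6 to give ketone 7, whose C20 is as labile as C8 in 22.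
- A dynamic enzymatic reduction converts racemic 7 into the anti (20S,21S)-alcohol 8.
- Silylation and chlorination of the remaining ethyl group give 11.

**4 ⇒ 1 + 2.** The common ring comes from twofold acylation of 1 with 2 and cyclodehydration of triketone 3 in one flask.

## Alternatives that were turned down

**Alternative 1:** the textbook cut at C11–C12.
- *Forward key step:* Nozaki–Hiyama–Kishi or alkenyllithium addition of alkenyl iodide A2 (C12–C23) to aldehyde A1 (C1–C11).
- *Stereochemistry:* Felkin–Anh addition to the α-methyl aldehyde A1 gives the 10,11-syn relationship, whereas the target is 10,11-anti. An oxidation/reduction correction would follow.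
- *C14:* it would have to be set early by auxiliary chemistry and then carried, as the most labile centre, through the construction of ring B.
- *Step economy:* both rings would be built separately by linear aldol/oxidation/cyclodehydration sequences, and O9, O11 and O21 would need three orthogonal protecting groups. The step count would be roughly double.

**Alternative 2:** the biomimetic cut of one ring C–O bond in each ring.
- *Forward key step:* twofold cyclodehydration of the acyclic bis(1,3,5-triketone) A3, which closes rings A and B together and erases C4, C6, C16 and C18.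
- *Value:* the rings are the cheapest part of the molecule (one step from 1), so this key step buys little.
- *Stability of A3:* C8, C14 and C20 are each α to a ketone, and C14 is also allylic. The O9 acetate is β to C7=O and O21 is β to C19=O, so elimination threatens. Alternative hemiketal closures compete.
- *Step economy:* A3 requires the whole 23-carbon chain to be built linearly with many redox adjustments.

**Alternative 3:** the cut at C10–C11 using ketone 7 twice.
- *Forward key step:* boron-mediated anti-aldol of ethyl ketone 7 (as C1–C10) with enal A4 (C11–C23) to give A5.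
- *Appeal:* this exposes the target as a pseudo-dimer of 7.
- *Regiochemistry:* C8–H of 7 is far more acidic than C10–H2, so enolisation would run the wrong way.
- *Stereocontrol:* 7 is racemic and labile, so face selectivity must come from a chiral boron reagent, and reagent-controlled anti-aldols of ethyl ketones are the weakest of that family. The ring carbonyls would also bind the boron Lewis acid.
- *Step economy:* A4 presupposes the C13–C14 bond, so the route becomes linear.

Key step: step 13

Assumption 1: in step 9 the (S)-4-benzylthiazolidinethione is taken to react through its non-chelated Z-enolate on the face away from the benzyl group, giving the (2S,3R)-anti adduct; the (R)-auxiliary is equally available if the sense is opposite.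

Assumption 2: the ligand antipode in step 13 and the enzyme in step 3 are selected by a short screen on these substrates; both ligand antipodes and ketoreductase panels are commercial.

## Steps

Step 1
Reactants: 1 pentan-3-one; 2 propanoic anhydride
Product: 4 2,6-diethyl-3,5-dimethyl-4H-pyran-4-one, via triketone 3 (not isolated)
Conditions: polyphosphoric acid, 110 °C
Reagents that add atoms: none
Why: Polyphosphoric acid C-acylates both α-carbons of 1 through its enol and then cyclodehydrates triketone 3 (enol oxygen onto the far carbonyl, loss of water), a long-known one-pot 4-pyranone synthesis. The two stereocentres of 3 vanish on ring closure.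

Step 2
Reactants: 4 2,6-diethyl-3,5-dimethyl-4H-pyran-4-one; 5 N-methoxy-N-methylpropanamide
Product: 7 2-ethyl-3,5-dimethyl-6-(3-oxopentan-2-yl)-4H-pyran-4-one (racemic), via sodium dienolate 6 (not isolated)
Conditions: 4 (2.2 equiv), NaHMDS (2.1 equiv), THF, −78 °C; 5 (1 equiv), −78 → 0 °C; 1 M HCl; surplus 4 recovered
Reagents that add atoms: none
Why: The two ethyl groups of 4 are equivalent, so vinylogous deprotonation raises no regiochemical question, and metallated 2-alkyl-4-pyranones are C-acylated at the exocyclic carbon with return of the ring (vinylogous Claisen-type condensation). The loosely paired sodium dienolate 6 is chosen as the more nucleophilic partner for the mildly electrophilic amide 5, and its second equivalent stores 7 as the stabilised enolate, so no free amide base meets 5 and no second addition occurs. C20 forms racemic and stays labile, which step 3 exploits.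

Step 3
Reactants: 7 2-ethyl-3,5-dimethyl-6-(3-oxopentan-2-yl)-4H-pyran-4-one
Product: 8 2-ethyl-6-[(2S,3S)-3-hydroxypentan-2-yl]-3,5-dimethyl-4H-pyran-4-one
Conditions: anti-selective Prelog-type ketoreductase (commercial panel), NADP+ (cat.), i-PrOH, phosphate buffer pH 8/DMSO, 30 °C
Reagents that add atoms: none
Why: This is a ketoreductase dynamic reductive kinetic resolution, a reaction type established for 2-alkyl-1,3-dicarbonyl compounds, including acyclic 2-methyl-1,3-diketones with an ethyl ketone end. C20–H, flanked by C21=O and C19 of ring B, racemises in the buffer, while the enzyme should accept only one enantiomer of the ketone and deliver hydride in the Prelog sense (ethyl as small group) to give (21S). Both new centres therefore come from the catalyst.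

Step 4
Reactants: 8 2-ethyl-6-[(2S,3S)-3-hydroxypentan-2-yl]-3,5-dimethyl-4H-pyran-4-one
Product: 9 2-ethyl-3,5-dimethyl-6-[(2S,3S)-3-(triethylsilyloxy)pentan-2-yl]-4H-pyran-4-one
Conditions: TESCl, imidazole, DMF, 0 °C → rt
Reagents that add atoms: chlorotriethylsilane CC[Si](Cl)(CC)CC
Why: Standard silylation of a secondary alcohol. The triethylsilyl ether tolerates amide base and the reductive coupling and leaves under buffered fluoride at the end.

Step 5
Reactants: 9 2-ethyl-3,5-dimethyl-6-[(2S,3S)-3-(triethylsilyloxy)pentan-2-yl]-4H-pyran-4-one
Product: 11 2-(1-chloroethyl)-3,5-dimethyl-6-[(2S,3S)-3-(triethylsilyloxy)pentan-2-yl]-4H-pyran-4-one (both C14 epimers), via lithium dienolate 10 (not isolated)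
Conditions: LiHMDS (1.05 equiv), THF, −78 °C; cannulated into C2Cl6 (1.5 equiv), THF, −78 °C
Reagents that add atoms: hexachloroethane ClC(Cl)(Cl)C(Cl)(Cl)Cl
Why: Kinetic deprotonation should take the open C14 methylene rather than the tertiary C20–H, which is shielded by the C18 methyl group and the silyloxy branch, and electrophiles attack lithiated 2-alkyl-4-pyranones at the exocyclic carbon. Inverse addition to excess chlorine donor suppresses proton exchange and double chlorination. The C14 configuration is irrelevant because step 13 erases it.

Step 6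
Reactants: 12 prop-2-yn-1-ol
Product: 14 (E)-3-iodo-2-methylprop-2-en-1-ol, via alkenylalane 13 (not isolated)
Conditions: Me3Al (3 equiv), Cp2ZrCl2 (25 mol %), CH2Cl2, 0 °C → rt; I2, THF, −30 °C; aq. Rochelle salt
Reagents that add atoms: trimethylaluminium C[Al](C)C; iodine II
Why: Zirconium-catalysed carboalumination (Negishi) adds methyl and aluminium syn across the alkyne with aluminium at the terminus, and iodinolysis retains configuration. This fixes the E geometry of the later C12=C13 bond and brings in the C12 methyl group.

Step 7
Reactants: 14 (E)-3-iodo-2-methylprop-2-en-1-ol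
Product: 15 (E)-3-iodo-2-methylprop-2-enal
Conditions: MnO2, CH2Cl2, rt
Reagents that add atoms: none
Why: Selective allylic alcohol oxidation on manganese dioxide under neutral conditions, without E/Z isomerisation or loss of iodine.

Step 8
Reactants: 16 (S)-4-benzyl-1,3-thiazolidine-2-thione; 17 propanoyl chloride
Product: 18 (S)-4-benzyl-3-propanoyl-1,3-thiazolidine-2-thione
Conditions: Et3N, DMAP (cat.), CH2Cl2, 0 °C
Reagents that add atoms: none
Why: Routine N-acylation of the auxiliary. The propanoyl group supplies C9, C10 and the C10 methyl group.

Step 9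
Reactants: 18 (S)-4-benzyl-3-propanoyl-1,3-thiazolidine-2-thione; 15 (E)-3-iodo-2-methylprop-2-enal
Product: 19 (2S,3R,4E)-1-[(4S)-4-benzyl-2-thioxo-1,3-thiazolidin-3-yl]-5-iodo-2,4-dimethyl-3-(trimethylsilyloxy)pent-4-en-1-one
Conditions: MgBr2·OEt2 (10 mol %), Et3N (2 equiv), TMSCl (1.5 equiv), EtOAc, rt; filtration through buffered silica
Reagents that add atoms: chlorotrimethylsilane C[Si](C)(C)Cl
Why: This is the magnesium halide-catalysed direct anti-aldol of N-acylthiazolidinethiones with non-enolisable α-branched enals: soft enolisation gives the Z-enolate, which attacks 15 through a boat-like transition state on the face away from the benzyl group. Silylation of the aldolate makes the addition irreversible and turns magnesium over. This sets C10 and C11 (10,11-anti), and the product is already O-protected and an active acyl donor.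

Step 10
Reactants: 4 2,6-diethyl-3,5-dimethyl-4H-pyran-4-one; 19 (2S,3R,4E)-1-[(4S)-4-benzyl-2-thioxo-1,3-thiazolidin-3-yl]-5-iodo-2,4-dimethyl-3-(trimethylsilyloxy)pent-4-en-1-one
Product: 22 2-ethyl-6-[(4S,5R,6E)-5-hydroxy-7-iodo-4,6-dimethyl-3-oxohept-6-en-2-yl]-3,5-dimethyl-4H-pyran-4-one (C8 epimers), via lithium dienolate 20 (not isolated), via silyl ether ketone 21 (not isolated)
Conditions: 4 (2.3 equiv), LiHMDS (2.2 equiv), THF, −78 °C; 19, −78 → −40 °C; 1 M HCl, THF, 0 °C
Reagents that add atoms: none
Why: N-Acylthiazolidinethiones transfer their acyl group to lithium enolates and lithiated phosphonates, here to the exocyclic carbon of the lithium dienolate 20, forming C8–C9; lithium is used for this union because its tighter ion pair is less basic towards C10–H of 19. The second equivalent of 20 turns ketone 21 into its C8 enolate, which blocks over-addition, shields C10 from epimerisation and O11 from β-elimination. Dilute acid then removes the trimethylsilyl group, and C8 is a mixture on purpose.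

Step 11
Reactants: 22 2-ethyl-6-[(4S,5R,6E)-5-hydroxy-7-iodo-4,6-dimethyl-3-oxohept-6-en-2-yl]-3,5-dimethyl-4H-pyran-4-one (C8 epimers); 23 propanal
Product: 25 (1E,3R,4R,5R,6R)-6-(6-ethyl-3,5-dimethyl-4-oxo-4H-pyran-2-yl)-5-hydroxy-1-iodo-2,4-dimethylhept-1-en-3-yl propanoate, via hemiacetal 24 (not isolated)
Conditions: SmI2 (30 mol %, pre-stirred with 23), THF, 0 °C; 23 (6 equiv) added slowly by syringe pump
Reagents that add atoms: none
Why: Proposed new method: the samarium-bound hemiacetal 24 delivers hydride within a chair-like chelate to one face of C9 (Evans–Tishchenko reduction, the closest known reaction type, which reliably gives the 1,3-anti diol monoester, here with the propanoate on O11 and O9 free); the new element is that C8, acidified by C9=O and ring A, is expected to epimerise through its samarium enolate faster than hydride shifts, helped by keeping 23 scarce. Under these Curtin–Hammett conditions the faster epimer is the one in which hydride enters anti to ring A with C8–H rather than C8–CH3 turned towards the branched C10 (Felkin–Anh), which gives the 8,9-anti, (8R,9R), product. The stereoconvergent aldol–Tishchenko reaction, where a reversible step before the hydride shift is funnelled in the same way, supports the idea.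

Step 12
Reactants: 25 (1E,3R,4R,5R,6R)-6-(6-ethyl-3,5-dimethyl-4-oxo-4H-pyran-2-yl)-5-hydroxy-1-iodo-2,4-dimethylhept-1-en-3-yl propanoate
Product: 26 (1E,3R,4R,5R,6R)-5-acetoxy-6-(6-ethyl-3,5-dimethyl-4-oxo-4H-pyran-2-yl)-1-iodo-2,4-dimethylhept-1-en-3-yl propanoate
Conditions: Ac2O, pyridine, DMAP (cat.), CH2Cl2, 0 °C
Reagents that add atoms: acetic anhydride CC(=O)OC(C)=O
Why: DMAP-catalysed acetylation of the only free hydroxyl group. Fast acylation at low temperature forestalls 1,3-migration of the propanoate from O11 to O9, and C8 is no longer labile once C9 is sp3.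

Step 13
Reactants: 26 (1E,3R,4R,5R,6R)-5-acetoxy-6-(6-ethyl-3,5-dimethyl-4-oxo-4H-pyran-2-yl)-1-iodo-2,4-dimethylhept-1-en-3-yl propanoate; 11 2-(1-chloroethyl)-3,5-dimethyl-6-[(2S,3S)-3-(triethylsilyloxy)pentan-2-yl]-4H-pyran-4-one (both C14 epimers)
Product: 28 (2R,3R,4R,5R,6E,8S)-3-acetoxy-2-(6-ethyl-3,5-dimethyl-4-oxo-4H-pyran-2-yl)-8-{3,5-dimethyl-4-oxo-6-[(2S,3S)-3-(triethylsilyloxy)pentan-2-yl]-4H-pyran-2-yl}-4,6-dimethylnon-6-en-5-yl propanoate, via C14 radical 27 (not isolated)
Conditions: NiCl2·dme (10 mol %), 2,2'-(cyclopropane-1,1-diyl)bis(3a,8a-dihydro-8H-indeno[1,2-d]oxazole) (one antipode, 11 mol %), Mn powder (3 equiv), NaI (0.5 equiv), DMA, 0 °C; 11 (1.3 equiv)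
Reagents that add atoms: none
Why: Nickel(0) inserts into the C13–I bond of 26 with retention of the E geometry, a nickel(I) halide abstracts chlorine from either C14 epimer of 11 to give the same planar radical 27 (delocalised into C15=C16–C17=O of ring B), 27 is captured at the alkenylnickel(II) centre, reductive elimination from nickel(III) forms C13–C14, and manganese returns nickel to the zero-valent state. The closest known reaction type is the nickel/bis(oxazoline)-catalysed asymmetric reductive cross-coupling of alkenyl halides with racemic secondary benzylic chlorides, flanked by the enantioconvergent alkenylation of racemic α-halo carbonyl compounds; 11 is both a heterobenzylic chloride and a vinylogous α-chloro ester. No ring is closed: the step joins the C1–C13 and C14–C23 halves in the middle of the chain. The one new stereocentre, C14, is set by the chiral ligand during capture and reductive elimination and not by the substrate, because the nearest centres C11 and C20 are held away by the alkene and by flat ring B, so both epimers of 11 are funnelled into (14S). Cross-selectivity over homocoupling rests on the different activation modes of the two halides, two-electron for C(sp2)–I and one-electron for C(sp3)–Cl. The allylic propanoate at C11 should survive because insertion into C–I is much faster than ionisation of a hindered trisubstituted allylic ester, and the esters, silyl ether and ring carbonyls are inert to manganese at 0 °C. The medium contains no base, so the doubly activated C14–H of 28 is neither epimerised nor moved into conjugation.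

Step 14
Reactants: 28 21-O-triethylsilyl ether of the target
Product: 29 (2R,3R,4R,5R,6E,8S)-3-acetoxy-2-(6-ethyl-3,5-dimethyl-4-oxo-4H-pyran-2-yl)-8-{6-[(2S,3S)-3-hydroxypentan-2-yl]-3,5-dimethyl-4-oxo-4H-pyran-2-yl}-4,6-dimethylnon-6-en-5-yl propanoate (CNP0265513.1)
Conditions: HF·pyridine, pyridine, THF, 0 °C
Reagents that add atoms: none
Why: Buffered HF·pyridine cleaves the secondary triethylsilyl ether, while both esters, the allylic C11–O bond and the base-sensitive C14 are left untouched. O21 is too far from the esters for acyl migration.

## Compound list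

1 | pentan-3-one | CCC(=O)CC | starting material
2 | propanoic anhydride | CCC(=O)OC(=O)CC | starting material
3 | 4,6-dimethylnonane-3,5,7-trione (stereoisomer mixture, not isolated) | CCC(=O)C(C)C(=O)C(C)C(=O)CC | intermediate
4 | 2,6-diethyl-3,5-dimethyl-4H-pyran-4-one | CCc1oc(CC)c(C)c(=O)c1C | intermediate
5 | N-methoxy-N-methylpropanamide | CCC(=O)N(C)OC | starting material
6 | sodium 2-ethyl-6-ethylidene-3,5-dimethyl-6H-pyran-4-olate (sodium dienolate of 4, not isolated) | CC=C1OC(CC)=C(C)C([O-])=C1C.[Na+] | intermediate
7 | 2-ethyl-3,5-dimethyl-6-(3-oxopentan-2-yl)-4H-pyran-4-one (racemic, C20 labile) | CCC(=O)C(C)c1oc(CC)c(C)c(=O)c1C | intermediate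
8 | 2-ethyl-6-[(2S,3S)-3-hydroxypentan-2-yl]-3,5-dimethyl-4H-pyran-4-one | CCc1oc([C@@H](C)[C@@H](O)CC)c(C)c(=O)c1C | intermediate
9 | 2-ethyl-3,5-dimethyl-6-[(2S,3S)-3-(triethylsilyloxy)pentan-2-yl]-4H-pyran-4-one | CCc1oc([C@@H](C)[C@@H](O[Si](CC)(CC)CC)CC)c(C)c(=O)c1C | intermediate
10 | lithium dienolate of 9, deprotonated at C14 (not isolated) | CC=C1OC([C@@H](C)[C@@H](O[Si](CC)(CC)CC)CC)=C(C)C([O-])=C1C.[Li+] | intermediate
11 | 2-(1-chloroethyl)-3,5-dimethyl-6-[(2S,3S)-3-(triethylsilyloxy)pentan-2-yl]-4H-pyran-4-one (both C14 epimers) | CC(Cl)c1oc([C@@H](C)[C@@H](O[Si](CC)(CC)CC)CC)c(C)c(=O)c1C | intermediate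
12 | prop-2-yn-1-ol | C#CCO | starting material
13 | [(E)-3-(dimethylalumanyloxy)-2-methylprop-1-enyl]dimethylalumane (not isolated) | C[Al](C)/C=C(\C)CO[Al](C)C | intermediate
14 | (E)-3-iodo-2-methylprop-2-en-1-ol | OC/C(C)=C/I | intermediate
15 | (E)-3-iodo-2-methylprop-2-enal | O=C/C(C)=C/I | intermediate
16 | (S)-4-benzyl-1,3-thiazolidine-2-thione | S=C1N[C@@H](Cc2ccccc2)CS1 | starting material
17 | propanoyl chloride | CCC(=O)Cl | starting material
18 | (S)-4-benzyl-3-propanoyl-1,3-thiazolidine-2-thione | CCC(=O)N1[C@@H](Cc2ccccc2)CSC1=S | intermediate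
19 | (2S,3R,4E)-1-[(4S)-4-benzyl-2-thioxo-1,3-thiazolidin-3-yl]-5-iodo-2,4-dimethyl-3-(trimethylsilyloxy)pent-4-en-1-one | C[Si](C)(C)O[C@@H](/C(C)=C/I)[C@H](C)C(=O)N1[C@@H](Cc2ccccc2)CSC1=S | intermediate
20 | lithium 2-ethyl-6-ethylidene-3,5-dimethyl-6H-pyran-4-olate (lithium dienolate of 4, not isolated) | CC=C1OC(CC)=C(C)C([O-])=C1C.[Li+] | intermediate
21 | 2-ethyl-6-[(4S,5R,6E)-7-iodo-4,6-dimethyl-3-oxo-5-(trimethylsilyloxy)hept-6-en-2-yl]-3,5-dimethyl-4H-pyran-4-one (C8 epimers, not isolated) | C[Si](C)(C)O[C@@H](/C(C)=C/I)[C@H](C)C(=O)C(C)c1oc(CC)c(C)c(=O)c1C | intermediate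
22 | 2-ethyl-6-[(4S,5R,6E)-5-hydroxy-7-iodo-4,6-dimethyl-3-oxohept-6-en-2-yl]-3,5-dimethyl-4H-pyran-4-one (C8 epimers) | O[C@@H](/C(C)=C/I)[C@H](C)C(=O)C(C)c1oc(CC)c(C)c(=O)c1C | intermediate
23 | propanal | CCC=O | starting material
24 | O11 hemiacetal of 22 with propanal (samarium-bound in the flask, not isolated) | CCC(O)O[C@@H](/C(C)=C/I)[C@H](C)C(=O)C(C)c1oc(CC)c(C)c(=O)c1C | intermediate
25 | (1E,3R,4R,5R,6R)-6-(6-ethyl-3,5-dimethyl-4-oxo-4H-pyran-2-yl)-5-hydroxy-1-iodo-2,4-dimethylhept-1-en-3-yl propanoate | CCC(=O)O[C@@H](/C(C)=C/I)[C@H](C)[C@@H](O)[C@@H](C)c1oc(CC)c(C)c(=O)c1C | intermediate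
26 | (1E,3R,4R,5R,6R)-5-acetoxy-6-(6-ethyl-3,5-dimethyl-4-oxo-4H-pyran-2-yl)-1-iodo-2,4-dimethylhept-1-en-3-yl propanoate | CCC(=O)O[C@@H](/C(C)=C/I)[C@H](C)[C@@H](OC(C)=O)[C@@H](C)c1oc(CC)c(C)c(=O)c1C | intermediate
27 | planar C14 radical derived from 11 (not isolated) | C[CH]c1oc([C@@H](C)[C@@H](O[Si](CC)(CC)CC)CC)c(C)c(=O)c1C | intermediate
28 | 21-O-triethylsilyl ether of the target, (8R,9R,10R,11R,12E,14S,20S,21S) | CCC(=O)O[C@@H](/C(C)=C/[C@H](C)c1oc([C@@H](C)[C@@H](O[Si](CC)(CC)CC)CC)c(C)c(=O)c1C)[C@H](C)[C@@H](OC(C)=O)[C@@H](C)c1oc(CC)c(C)c(=O)c1C | intermediate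
29 | CNP0265513.1, (8R,9R,10R,11R,12E,14S,20S,21S) | CCC(=O)O[C@@H](/C(C)=C/[C@H](C)c1oc([C@@H](C)[C@@H](O)CC)c(C)c(=O)c1C)[C@H](C)[C@@H](OC(C)=O)[C@@H](C)c1oc(CC)c(C)c(=O)c1C | target

## Step count and risk

Total step count: 14.

Longest linear sequence: 8 steps (steps 6, 7, 9, 10, 11, 12, 13, 14). The ring-B branch (steps 1–5, 13, 14) has 7.

Least certain steps:

**Step 11 (Proposed new method).**
- *What may go wrong:* the reduction itself should work, but C8 may epimerise more slowly than hydride shifts. Both epimers would then be reduced and selectivity at C8 would be poor. Retro-aldol cleavage of C10–C11 on the samarium alkoxide, binding of samarium by the ring carbonyl, and drift of the propanoate from O11 to O9 are secondary concerns.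
- *Fallback (known chemistry, from 19 back to 26):* C9 is set by addition to an aldehyde instead of by reduction. DIBAL-H cleaves the auxiliary from 19 to give (2S,3R,4E)-5-iodo-2,4-dimethyl-3-(trimethylsilyloxy)pent-4-enal F1. Lithium dienolate 20, made from 4 as in step 10, adds to it under Felkin–Anh and 1,3-anti control, which reinforce each other in a 2,3-anti aldehyde, and the 8,9-anti carbinol F2 is separated from its C8 epimer. Acetylation gives the C9 acetate F3, citric acid in methanol frees the C11 alcohol F4, and propanoic anhydride with DMAP gives 26.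

**Step 13 (key step).**
- *What may go wrong:* low facial selectivity at C14, because ring B with its flanking C16 methyl group is not a plain arene. Dimerisation or reduction of radical 27 may outrun its capture. Oxidative addition to the hindered trisubstituted iodide may be slow, and nickel may attack the allylic propanoate.
- *Fallback (from 11 and 26 back to 28):* stereoconvergence is given up. Zinc dust with LiCl in THF turns 11 into the secondary organozinc chloride F5, and a palladium-catalysed Negishi coupling with 26, a known union of secondary benzylic zinc reagents with alkenyl iodides under non-basic conditions, gives 28 together with its (14R)-epimer F6. The two are separated by chromatography.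

**Step 3.**
- *What may go wrong:* no enzyme may accept the bulky ring-B side of the ketone, or C20 may racemise too slowly in buffer, so that conversion stalls halfway or diastereoselectivity erodes.
- *Fallback (from 7 back to 8):* reduction with NaBH4/CeCl3 in MeOH at −78 °C follows the Felkin–Anh model (ring B as large group) and should favour the racemic anti alcohol, that is 8 together with 2-ethyl-6-[(2R,3R)-3-hydroxypentan-2-yl]-3,5-dimethyl-4H-pyran-4-one F7. A lipase with vinyl acetate acylates the (21R)-enantiomer, following the Kazlauskas rule, to give the (2R,3R)-acetate F8 and leaves 8. F8 is returned to 7 by methanolysis and oxidation, so no material is lost.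

**Step 10.**
- *What may go wrong:* proton transfer from the acidic C10–H of imide 19 to the basic dienolate may compete with acyl transfer, causing loss of the auxiliary by another path or erosion at C10. The union of two branched partners may also be slow.
- *Fallback (from 19 back to 21):* the bond is made at the aldehyde oxidation level, where addition is fast. The aldehyde F1 described above takes up 20 at −78 °C to give the carbinol mixture F9 (all C8/C9 isomers, none of which matters). Dess–Martin oxidation gives 21, and dilute acid then gives 22.

**Step 5.**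
- *What may go wrong:* competing deprotonation at C20 would cause epimerisation or loss of silanolate, and proton exchange between product and dienolate would lead to double chlorination.
- *Fallback (from 8 back to 11):* the free alcohol 8 is treated with two equivalents of base. The O21 alkoxide forms first, and its charge next to C20 disfavours deprotonation there. The second equivalent removes a C14 proton, and chlorination gives the chloro alcohol F10, which is silylated with TESOTf/2,6-lutidine to give 11.

## Further compounds

F1 | step 11 | (2S,3R,4E)-5-iodo-2,4-dimethyl-3-(trimethylsilyloxy)pent-4-enal | C[Si](C)(C)O[C@@H](/C(C)=C/I)[C@H](C)C=O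
F2 | step 11 | 8,9-anti carbinol, 2-ethyl-6-[(2R,3R,4R,5R,6E)-3-hydroxy-7-iodo-4,6-dimethyl-5-(trimethylsilyloxy)hept-6-en-2-yl]-3,5-dimethyl-4H-pyran-4-one | C[Si](C)(C)O[C@@H](/C(C)=C/I)[C@H](C)[C@@H](O)[C@@H](C)c1oc(CC)c(C)c(=O)c1C
F3 | step 11 | C9 acetate of F2 | C[Si](C)(C)O[C@@H](/C(C)=C/I)[C@H](C)[C@@H](OC(C)=O)[C@@H](C)c1oc(CC)c(C)c(=O)c1C
F4 | step 11 | C11 alcohol (C9 acetate, O11 free) | O[C@@H](/C(C)=C/I)[C@H](C)[C@@H](OC(C)=O)[C@@H](C)c1oc(CC)c(C)c(=O)c1C
F5 | step 13 | secondary organozinc chloride from 11 | CC([Zn]Cl)c1oc([C@@H](C)[C@@H](O[Si](CC)(CC)CC)CC)c(C)c(=O)c1C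
F6 | step 13 | (14R)-epimer of 28 | CCC(=O)O[C@@H](/C(C)=C/[C@@H](C)c1oc([C@@H](C)[C@@H](O[Si](CC)(CC)CC)CC)c(C)c(=O)c1C)[C@H](C)[C@@H](OC(C)=O)[C@@H](C)c1oc(CC)c(C)c(=O)c1C
F7 | step 3 | 2-ethyl-6-[(2R,3R)-3-hydroxypentan-2-yl]-3,5-dimethyl-4H-pyran-4-one | CCc1oc([C@H](C)[C@H](O)CC)c(C)c(=O)c1C
F8 | step 3 | (2R,3R)-acetate of F7 | CCc1oc([C@H](C)[C@H](OC(C)=O)CC)c(C)c(=O)c1C
F9 | step 10 | carbinol mixture (C8 and C9 undefined) from F1 and 20 | C[Si](C)(C)O[C@@H](/C(C)=C/I)[C@H](C)C(O)C(C)c1oc(CC)c(C)c(=O)c1C
F10 | step 5 | chloro alcohol, 2-(1-chloroethyl)-6-[(2S,3S)-3-hydroxypentan-2-yl]-3,5-dimethyl-4H-pyran-4-one | CC(Cl)c1oc([C@@H](C)[C@@H](O)CC)c(C)c(=O)c1C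
A1 | alternative 1 | C1–C11 aldehyde, C8–C10 arranged as in 29, O9 as TBS ether | O=C[C@H](C)[C@@H](O[Si](C)(C)C(C)(C)C)[C@@H](C)c1oc(CC)c(C)c(=O)c1C
A2 | alternative 1 | C12–C23 (E)-alkenyl iodide, C14, C20, C21 as in 29, O21 as TES ether | I/C(C)=C/[C@H](C)c1oc([C@@H](C)[C@@H](O[Si](CC)(CC)CC)CC)c(C)c(=O)c1C
A3 | alternative 2 | acyclic bis(1,3,5-triketone), C4, C6, C16, C18 undefined | CCC(=O)O[C@@H](/C(C)=C/[C@H](C)C(=O)C(C)C(=O)C(C)C(=O)[C@@H](C)[C@@H](O[Si](CC)(CC)CC)CC)[C@H](C)[C@@H](OC(C)=O)[C@@H](C)C(=O)C(C)C(=O)C(C)C(=O)CC
A4 | alternative 3 | C11–C23 enal | O=C/C(C)=C/[C@H](C)c1oc([C@@H](C)[C@@H](O[Si](CC)(CC)CC)CC)c(C)c(=O)c1C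
A5 | alternative 3 | C10–C11 anti-aldol adduct of 7 and A4 (C8 undefined) | O[C@@H](/C(C)=C/[C@H](C)c1oc([C@@H](C)[C@@H](O[Si](CC)(CC)CC)CC)c(C)c(=O)c1C)[C@H](C)C(=O)C(C)c1oc(CC)c(C)c(=O)c1C
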